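## Analysis of the target

Target 39 is a cis,cis-germacranolide: a ten-membered carbocycle (C1–C10) with two trisubstituted, ring-cis olefins, C1=C10 (1(10)Z) and C4=C5 (4E by the sequence rule, because C15 bears oxygen). Each olefin carries a hydroxymethyl group (C14 on C10, C15 on C4), and a trans α-methylene-γ-butyrolactone is fused across C6–C7 (O6–C12(=O)–C11(=C13H2)–C7). Four contiguous ring stereocentres, C6–C9 (6R,7S,8R,9S), carry in turn the lactone oxygen, the lactone carbon C11, an (S)-2-methylbutanoate and an acetate; drawn on a six-membered ring, O6, O8 and O9 share one face and C11 takes the other. The exocyclic enoate is a Michael acceptor, C6–O and C9–O are allylic and ionisable by zerovalent palladium, and the C9 acetate can migrate to O8 or O14 under base. The difficulty is threefold: closing a ten-membered ring that holds two cis trisubstituted olefins, fixing a stereotetrad on a floppy medium ring, and telling four oxygen functions apart. The route rests on one feature: C5 and C10 are sp2 carbons facing each other across the ring, each bonded to one end of the stereotetrad (C6 and C9). Joining them gives a Δ5(10)-octalin whose ring B (C5–C10) is a cyclohexene carrying C6–C9 and whose ring A (C1–C5, C10) is a plain cyclohexane, so the macrocycle is the oxidative seco form of a bicycle. Germacrane numbering is kept for every bicyclic and ten-membered compound below.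

## Retrosynthetic reasoning

**Acyl groups and silyl ethers (39 ⇐ 38 ⇐ 37 ⇐ 36 ⇐ 34 ⇐ 33).** The two C–O ester bonds and the two primary O–Si bonds are cut last, because esters would not survive the enolate steps. O8 is acylated before O9, so that a free hydroxyl never sits beside the migration-prone acetate under acylation conditions. O8 (benzylic ether), O9 (triethylsilyl) and O14/O15 (triisopropylsilyl) are released by three unrelated reagent types.

**C11=C13 (33 ⇐ 31).** The exocyclic methylene is cut back to the saturated lactone. The forward Mannich/elimination needs the lactone enolate, so it is placed where the lactone is the only carbonyl group in the molecule.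

**C10–C14 and the C15 alcohol (31 ⇐ 30 ⇐ 29 ⇐ 27 ⇐ 26).** The C10–C14 bond is cut to a C10 enol triflate, so that C14 arrives by cross-coupling with retention of olefin geometry. C15 is traced to a carboxyl group, which is reduced through the free acid so that the lactone is not touched.

**The two olefins from two ketones (26 ⇐ 25 ⇐ 24).** C4=C5 and C1=C10 are both traced to enol triflates of the 5,10-diketone. Carrying C15 as an ester makes C5/C4 a β-keto ester. Its enolate forms first and only towards C4, and it also protects C5 from transannular aldol attack while the C10 ketone is enolised kinetically towards C1. The ester further activates the C5 triflate, so the two triflates can be told apart.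

**Key disconnection (24 ⇐ 23).** The C5–C10 bond is re-formed as a tetrasubstituted olefin. This turns the ten-membered ring into two six-membered rings and moves every stereochemical problem onto a cyclohexene. Forward, ozonolysis must cleave this one olefin and leave C6 and C9 unepimerised.

**Oxidation state of C15 and protection of O9 (23 ⇐ 22 ⇐ 21 ⇐ 20).** These are functional-group changes only. The primary alcohol is oxidised before the key step because a β-keto acid could not be handled after it.

**Lactone and C11 (20 ⇐ 18 ⇐ 17 ⇐ 15).** The O6–C12 bond is cut, then the C11 carbon is removed by an Arndt–Eistert transform. This is preferred because a cycloaddition can deliver a C7 carboxyl directly, whereas a C7 acetic acid unit would not activate a dienophile.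

**C7 configuration (15 ⇐ 13).** The trans relationship of C11 to O6 and O8 is traced to the all-cis isomer through base equilibration. The endo cycloadduct has the wrong, less stable C7 configuration, and only C7 is epimerisable.

**Ring B (13 ⇐ 9 + 12).** C6–C7 and C8–C9 are cut in a Diels–Alder transform. No other pairing leaves the new olefin at C5=C10. The two diene termini are made electronically different (silyloxy at C6, acetoxy at C9) so that the ester-bearing carbon of 12 bonds to C6. The C4 stereocentre of 9 directs the facial approach and so carries the absolute configuration.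

**Differentiated diene and dienophile (9 ⇐ 8 ⇐ 7 ⇐ 6; 12 ⇐ 10 + 11).** The two enol derivatives are cut back one at a time to an aldehyde and an ester. The ring-A precursor must therefore hold C6 and C9 at different oxidation levels.

**Ring A (6 ⇐ 5 ⇐ 3 + 4; 3 ⇐ 2 ⇐ 1).** C4–C5 and C1–C10 are cut in a second Diels–Alder transform. An iminium-catalysed version gives aldehyde (C6) and ester (C9) on adjacent carbons, sets C4 enantioselectively, and uses only achiral starting materials.

## Alternatives that were turned down

**Alternative 1:** The disconnection is at the lactone carbonyl: O6–C12 and C11–C12 are cut together, so the last intermediate is the complete, fully acylated ring with a free C6 hydroxyl and a C7 ethynyl group (A2).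

- Forward step: divalent palladium activates the alkyne and joins it to the C6 hydroxyl and carbon monoxide, closing the methylene lactone to give A1, the bis-silyl ether of the target.
- For: the Michael acceptor is made in the last skeletal step, no enolate is needed, and the trans fusion is fixed in advance by C6 and C7.
- Against: A2 is itself a cis,cis-cyclodecadiene with the full stereotetrad, so the ring and its stereocentres remain unsolved. Its C6 hydroxyl and C9 acetate are allylic, and the reducing atmosphere generates zerovalent palladium, which ionises such groups.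
- Comparison: on the endgame this plan is stronger than the chosen route, where the lactone enolate of step 24 forces both acylations to the very end. The chosen route offers in exchange a ring construction and a stereotetrad set on a six-membered ring.

**Alternative 2:** A transannular C4–C9 bond is added retrosynthetically, so the ring becomes a cis-decalin that is opened again by fragmentation.

- Forward step: a tertiary C9 alkoxide pushes, C4–C9 breaks and a C5 sulfonate leaves, giving the C9 ketone and the C4=C5 olefin of dienone A3.
- For: the concerted fragmentation copies the fixed anti-periplanar geometry of a six-membered ring into the olefin. On olefin geometry it is stronger than the chosen route, which relies on the ring-cis preference of medium-ring enolates.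
- Against: C9 is destroyed and must be recreated by reducing an α-alkoxy enone on the flexible ring. The strongly basic conditions sit next to a β-alkoxy ketone in A3. The bicyclic substrate needs two fully substituted fusion carbons and a defined sulfonate, which is six stereocentres to deliver four. The lactone still has to be made afterwards by adjusting the oxidation level of the side chain.
- Comparison: the chosen route sets no stereocentre on the macrocycle and discards only one (C4).

**Alternative 3:** The C6–C7 bond is cut and traced to an O–C13 allylic ether inside a thirteen-membered ring.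

- Forward step: tin–lithium exchange at C6 gives an α-alkoxy carbanion that undergoes a [2,3]-Wittig shift. This forms C6–C7, frees O6, moves the olefin to C11=C13, and contracts the ring to carbinol A4.
- For: one pericyclic step makes a skeletal bond, two stereocentres and the methylene carbon. A thirteen-membered ether is easier to close than a ten-membered carbocycle, and the plan is more convergent than the chosen route.
- Against: the C6/C7 outcome depends on the folding of a large ring with two trisubstituted olefins and is hard to predict. A [1,2]-shift competes. In A4, C12 is still an allylic alcohol and must be oxidised selectively among three other allylic oxygen functions before lactonisation.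
- Comparison: the chosen route gives up convergence for stereocontrol by the endo rule and one equilibration, both on a cyclohexene.

Key step: step 17

Remark: compounds 1, 4, 10, 11 and 35 are taken as commercially available. The C4 configuration of the bicyclic intermediates is sacrificial; it steers step 9 and is erased in step 18.

## Route

Step 1
Reactants: 1 (2E)-penta-2,4-dienoic acid
Product: 2 (2E)-penta-2,4-dien-1-ol
Conditions: LiAlH4, Et2O, 0 °C; aq. NaOH work-up
Reagents that add atoms: none
Why: Hydride reduction of a carboxylic acid to the primary alcohol; 1,2-reduction leaves the conjugated diene in place.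

Step 2
Reactants: 2 (2E)-penta-2,4-dien-1-ol
Product: 3 triisopropyl{[(2E)-penta-2,4-dien-1-yl]oxy}silane
Conditions: iPr3SiCl, imidazole, CH2Cl2, 0 → 20 °C
Reagents that add atoms: chlorotriisopropylsilane, CC(C)[Si](Cl)(C(C)C)C(C)C
Why: Standard silylation of a primary alcohol; the bulky silyl ether survives the mildly acidic aqueous medium of step 3 and later shields one face of the ring-A diene.

Step 3
Reactants: 3 triisopropyl{[(2E)-penta-2,4-dien-1-yl]oxy}silane; 4 ethyl (2E)-4-oxobut-2-enoate
Product: 5 ethyl (1S,2S,3S)-2-formyl-3-{[(triisopropylsilyl)oxy]methyl}cyclohex-4-ene-1-carboxylate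
Conditions: (5S)-5-benzyl-2,2,3-trimethylimidazolidin-4-one·HCl (20 mol %), MeCN/H2O (95:5), 0 → 20 °C; minor exo adduct removed by chromatography
Reagents that add atoms: none
Why: Iminium-catalysed Diels–Alder reaction; the substituted diene terminus bonds to the carbon bearing the activated formyl group (ortho rule), the endo mode puts formyl cis to the silyloxymethyl group, and the benzyl group of the catalyst shields one face of the E-iminium ion, which sets C4 (S) and with it the absolute configuration of the whole route. The trans dienophile keeps formyl and ester trans.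

Step 4
Reactants: 5 ethyl (1S,2S,3S)-2-formyl-3-{[(triisopropylsilyl)oxy]methyl}cyclohex-4-ene-1-carboxylate
Product: 6 ethyl (1S,2S,3S)-2-formyl-3-{[(triisopropylsilyl)oxy]methyl}cyclohexane-1-carboxylate
Conditions: H2 (1 atm), Pd/C (5 % Pd), EtOAc, 20 °C
Reagents that add atoms: none
Why: Catalytic hydrogenation of the disubstituted ring olefin, so that the tetrasubstituted olefin formed in step 9 is later the only one offered to ozone; aldehyde, ester and silyl ether are inert.

Step 5
Reactants: 6 ethyl (1S,2S,3S)-2-formyl-3-{[(triisopropylsilyl)oxy]methyl}cyclohexane-1-carboxylate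
Product: 7 ethyl (1S,3S)-2-[(E)-(triethylsilyloxy)methylidene]-3-{[(triisopropylsilyl)oxy]methyl}cyclohexane-1-carboxylate
Conditions: Et3SiOTf, Et3N, CH2Cl2, −78 → 0 °C
Reagents that add atoms: triethylsilyl trifluoromethanesulfonate, CC[Si](CC)(CC)OS(=O)(=O)C(F)(F)F
Why: Soft enolisation converts only the aldehyde into its silyl enol ether; the E isomer (oxygen syn to C4, whose side chain turns axial to relieve allylic strain) should predominate, and it is the only isomer that can later react as a diene.

Step 6
Reactants: 7 ethyl (1S,3S)-2-[(E)-(triethylsilyloxy)methylidene]-3-{[(triisopropylsilyl)oxy]methyl}cyclohexane-1-carboxylate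
Product: 8 (1S,3S)-2-[(E)-(triethylsilyloxy)methylidene]-3-{[(triisopropylsilyl)oxy]methyl}cyclohexane-1-carbaldehyde
Conditions: i-Bu2AlH (1.1 equiv), CH2Cl2, −78 °C; aq. KNaC4H4O6 (sodium potassium tartrate)
Reagents that add atoms: none
Why: Partial reduction of the α-branched ester stops at the aldehyde through the stable tetrahedral aluminium hemiacetal at −78 °C; the silyl enol ether survives the hydride and the neutral work-up.

Step 7
Reactants: 8 (1S,3S)-2-[(E)-(triethylsilyloxy)methylidene]-3-{[(triisopropylsilyl)oxy]methyl}cyclohexane-1-carbaldehyde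
Product: 9 (E)-{(3S)-2-[(E)-(triethylsilyloxy)methylidene]-3-{[(triisopropylsilyl)oxy]methyl}cyclohexylidene}methyl acetate
Conditions: Ac2O, Et3N, DMAP (10 mol %), CH2Cl2, 20 °C
Reagents that add atoms: acetic anhydride, CC(=O)OC(C)=O
Why: O-Acetylation of the aldehyde enolate gives the enol acetate with oxygen syn to the unsubstituted ring CH2 (E); the diene now has a strong donor at C6 and a weak donor at C9, which is what fixes the regiochemistry of step 9.

Step 8
Reactants: 10 ethyl (2Z)-3-iodoprop-2-enoate; 11 (4-methoxyphenyl)methanol
Product: 12 ethyl (2Z)-3-[(4-methoxybenzyl)oxy]prop-2-enoate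
Conditions: NaH (1.0 equiv), THF, 0 °C; then 10, −78 → −20 °C
Reagents that add atoms: none
Why: Nucleophilic vinylic substitution (addition–elimination) of iodide by the alkoxide with retention of the Z geometry; one equivalent of alkoxide at low temperature limits isomerisation, and any E isomer is removed by chromatography.

Step 9
Reactants: 9 (E)-{(3S)-2-[(E)-(triethylsilyloxy)methylidene]-3-{[(triisopropylsilyl)oxy]methyl}cyclohexylidene}methyl acetate; 12 ethyl (2Z)-3-[(4-methoxybenzyl)oxy]prop-2-enoate
Product: 13 all-cis octalin ester (ethyl 9-acetoxy-8-(4-methoxybenzyloxy)-6-(triethylsilyloxy)-4-[(triisopropylsilyloxy)methyl]-Δ5(10)-octalin-7-carboxylate; O6, C7 ester, O8 and O9 on one face and the C4 side chain on the other)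
Conditions: toluene, 2,6-di-tert-butyl-4-methylphenol (cat.), 135 °C, sealed tube
Reagents that add atoms: none
Why: Thermal normal-demand Diels–Alder reaction: the silyloxy group at C6 is the stronger donor, so the larger HOMO coefficient lies at C9 and pairs with the β-carbon (C8) of the push–pull acrylate, giving C6–C7 and C8–C9. The endo rule puts ester and benzyloxy group cis to both enol oxygens, and the dienophile adds anti to the axial C4 side chain, which sets C6, C8 and C9 in their final absolute configuration.

Step 10
Reactants: 13 all-cis octalin ester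
Product: 15 octalin 7-carboxylic acid (9-hydroxy; carboxyl trans to O6 and O8), via trans hydroxy ester 14 (not isolated)
Conditions: NaOEt (0.2 equiv), EtOH, 20 °C; then LiOH, THF/H2O, 40 °C; then 1 M HCl to pH 4
Reagents that add atoms: lithium hydroxide, [Li+].[OH-]
Why: Ethoxide removes the acetate and equilibrates the only epimerisable centre, C7, to the isomer with the ester equatorial and trans to both neighbours; an alkoxide at C8 is a poor leaving group and nothing next to O9 can migrate, and hydroxide then saponifies the ester.

Step 11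
Reactants: 15 octalin 7-carboxylic acid
Product: 17 C7 diazomethyl ketone, via mixed carbonic anhydride 16 (not isolated)
Conditions: i-BuOCOCl, N-methylmorpholine, THF, −20 °C; then CH2N2, Et2O, 0 °C
Reagents that add atoms: diazomethane, C=[N+]=[N-]
Why: First half of the Arndt–Eistert homologation; the carboxylate is acylated far faster than the hindered secondary C9 hydroxyl, and the mixed anhydride acylates diazomethane without acid that would harm the silyl ethers.

Step 12
Reactants: 17 C7 diazomethyl ketone
Product: 18 octalin 7-acetic acid (C11–C12 chain in place)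
Conditions: PhCO2Ag (10 mol %), Et3N, THF/H2O (9:1), 20 °C, dark
Reagents that add atoms: water, O
Why: Wolff rearrangement; C7 migrates with retention and the ketene is trapped by water, because the C9 hydroxyl lies on the opposite face and cannot reach it.

Step 13
Reactants: 18 octalin 7-acetic acid
Product: 20 trans-fused 12,6-lactone diol (free C9 and C15 hydroxyls), via triol acid 19 (not isolated)
Conditions: HF·pyridine, pyridine, THF, 0 → 20 °C; then PPTS (cat.), toluene, 50 °C
Reagents that add atoms: none
Why: Buffered fluoride removes the secondary triethylsilyl and primary triisopropylsilyl ethers; the γ-hydroxy acid then closes the five-membered lactone on O6, the only hydroxyl that can do so, since O8 is blocked and O9 and O15 would need medium or bridged rings.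

Step 14
Reactants: 20 trans-fused 12,6-lactone diol
Product: 21 lactone 15-oic acid (C4 carboxylic acid; C9 hydroxyl free)
Conditions: TEMPO (20 mol %), PhI(OAc)2 (2.5 equiv), MeCN/pH 7 buffer (NaH2PO4/Na2HPO4) (1:1), 0 → 20 °C
Reagents that add atoms: water, O
Why: Nitroxyl-catalysed oxidation is selective for the primary alcohol over the hindered secondary one and carries the aldehyde hydrate on to the acid in water; the neutral buffer limits migration of the β,γ-olefin into conjugation at the aldehyde stage.

Step 15
Reactants: 21 lactone 15-oic acid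
Product: 22 lactone 2,2,2-trichloroethyl ester
Conditions: Cl3CCH2OH, EDC·HCl, DMAP (5 mol %), CH2Cl2, 0 °C
Reagents that add atoms: 2,2,2-trichloroethanol, OCC(Cl)(Cl)Cl
Why: Carbodiimide esterification; the trichloroethyl ester is inert to ozone, has no olefin, and is later removed by zinc. The C9 hydroxyl is hindered and lies on the face opposite to C15, so it neither lactonises nor competes.

Step 16
Reactants: 22 lactone 2,2,2-trichloroethyl ester
Product: 23 octalin lactone (C4 trichloroethyl ester; C8 4-methoxybenzyl ether; C9 triethylsilyl ether)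
Conditions: Et3SiOTf, 2,6-lutidine, CH2Cl2, −78 °C
Reagents that add atoms: triethylsilyl trifluoromethanesulfonate, CC[Si](CC)(CC)OS(=O)(=O)C(F)(F)F
Why: Silyl triflate silylation of the hindered allylic alcohol under non-nucleophilic base, which does not isomerise the β,γ-unsaturated ester.

Step 17
Reactants: 23 octalin lactone
Product: 24 ten-membered 5,10-diketone with fused trans lactone (C4 trichloroethyl ester; C8 4-methoxybenzyl ether; C9 triethylsilyl ether)
Conditions: O3/O2, CH2Cl2/MeOH (4:1), NaHCO3, Sudan Red 7B as indicator, −78 °C; then Me2S, −78 → 20 °C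
Reagents that add atoms: ozone, [O-][O+]=O
Why: Ozone adds as a 1,3-dipole to the electron-rich tetrasubstituted C5=C10 olefin; the primary ozonide cleaves to a ketone and a carbonyl oxide, methanol traps the carbonyl oxide as a methoxy hydroperoxide, and Me2S reduces it to the second ketone. The closest known reaction type is the ozonolysis of 9,10-octalins to cyclodecane-1,6-diones. The ten-membered ring is not closed by bond formation: it appears when the fusion bond shared by the two six-membered rings is cut, which is a ring expansion by scission. No stereocentre is created; C6–C9 and the trans lactone are carried over unchanged, and C4 is now labile but irrelevant. The step needs chemoselectivity for one olefin: it is the only C=C bond present, and it reacts with ozone several orders of magnitude faster than the anisyl ring, so the dye end-point at −78 °C stops the addition in time. Methanol trapping keeps the carbonyl oxide from rearranging towards the oxygen-bearing C6 or C9. The buffered, neutral reductive work-up avoids epimerisation at C6 and C9 and transannular aldol reaction of the 1,6-diketone.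

Step 18
Reactants: 24 ten-membered 5,10-diketone
Product: 25 bis(enol triflate) (C4=C5–OTf and C1=C10–OTf, both ring-cis)
Conditions: KN(SiMe3)2 (2.2 equiv), THF, −78 °C; then ArNTf2 (Ar = 5-chloropyridin-2-yl, 2.4 equiv), −78 → −20 °C
Reagents that add atoms: N-(5-chloropyridin-2-yl)-1,1,1-trifluoro-N-(trifluoromethylsulfonyl)methanesulfonamide, FC(F)(F)S(=O)(=O)N(c1ccc(Cl)cn1)S(=O)(=O)C(F)(F)F
Why: The first equivalent of base gives the β-keto ester enolate, which can only lie towards C4 and removes C5 as an electrophile for transannular aldol reaction; the second deprotonates the C10 ketone kinetically at the C1 methylene, away from the silyloxy-bearing C9. O-Triflation fixes both olefins, and the ten-membered ring together with chelation of the keto ester enolate enforces the ring-cis geometry of the target.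

Step 19
Reactants: 25 bis(enol triflate)
Product: 26 C10 enol triflate enoate (C5–H; C4 trichloroethyl ester)
Conditions: Pd(OAc)2 (5 mol %), PPh3 (10 mol %), HCO2H (1.5 equiv), Et3N (3 equiv), DMF, 20 °C
Reagents that add atoms: none
Why: Palladium-catalysed formate reduction of a vinyl triflate with retention of geometry; oxidative addition to zerovalent palladium is much faster at the ester-activated C5 triflate than at the unactivated C10 triflate, so only C5 is reduced at room temperature.

Step 20
Reactants: 26 C10 enol triflate enoate
Product: 27 C10 enol triflate 15-oic acid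
Conditions: Zn dust, THF/1 M aq. NH4OAc (4:1), 20 °C
Reagents that add atoms: none
Why: Reductive β-elimination of the 2,2,2-trichloroethyl group by zinc frees the carboxylic acid at near-neutral pH, which the silyl ether, lactone and vinyl triflate tolerate.

Step 21
Reactants: 27 C10 enol triflate 15-oic acid
Product: 29 C10 enol triflate 15-ol (allylic alcohol at C15), via mixed carbonic anhydride 28 (not isolated)
Conditions: i-BuOCOCl, N-methylmorpholine, THF, −15 °C; then NaBH4, MeOH, −15 → 0 °C
Reagents that add atoms: none
Why: The activated anhydride is reduced by borohydride to the primary allylic alcohol at a temperature where the γ-lactone and the vinyl triflate do not react, which a direct ester reduction could not achieve.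

Step 22
Reactants: 29 C10 enol triflate 15-ol
Product: 30 14,15-diol (C9 triethylsilyl ether; C8 4-methoxybenzyl ether; saturated lactone)
Conditions: Bu3SnCH2OH, Pd(PPh3)4 (5 mol %), LiCl (3 equiv), 1,4-dioxane, 80 °C
Reagents that add atoms: tributyl(hydroxymethyl)stannane, CCCC[Sn](CO)(CCCC)CCCC
Why: Stille coupling of the vinyl triflate with a hydroxymethyl stannane installs C14 on C10 with retention of the ring-cis olefin; free hydroxyl groups are tolerated.

Step 23
Reactants: 30 14,15-diol
Product: 31 14,15-bis(triisopropylsilyl) ether
Conditions: iPr3SiCl, imidazole, DMF, 0 → 20 °C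
Reagents that add atoms: chlorotriisopropylsilane, CC(C)[Si](Cl)(C(C)C)C(C)C
Why: Silylation of both primary allylic alcohols; primary triisopropylsilyl ethers outlast the later acidic removal of the secondary triethylsilyl ether and fall only to fluoride at the end.

Step 24
Reactants: 31 14,15-bis(triisopropylsilyl) ether
Product: 33 α-methylene lactone, via Mannich base 32 (not isolated)
Conditions: LiN(iPr)2 (1.2 equiv), THF, −78 °C; then CH2=NMe2+ I−, −78 → 0 °C; then MeI, MeOH, 20 °C; then aq. NaHCO3, CH2Cl2
Reagents that add atoms: dimethyl(methylidene)ammonium iodide, C=[N+](C)C.[I-]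
Why: Mannich reaction of the lactone enolate, then quaternisation and β-elimination of trimethylamine; the lactone α-CH2 is the only acidic C–H left, which is why this step precedes both acylations.

Step 25
Reactants: 33 α-methylene lactone
Product: 34 8-alcohol (C9 triethylsilyl ether retained)
Conditions: DDQ, CH2Cl2/pH 7 buffer (NaH2PO4/Na2HPO4) (10:1), 0 °C
Reagents that add atoms: none
Why: Oxidative cleavage of the 4-methoxybenzyl ether by benzylic hydride abstraction; silyl ethers, both olefins and the enoate are untouched under buffered conditions.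

Step 26
Reactants: 34 8-alcohol; 35 (2S)-2-methylbutanoic acid
Product: 36 8-[(2S)-2-methylbutanoate] (C9 triethylsilyl ether)
Conditions: EDC·HCl, DMAP, CH2Cl2, 0 → 20 °C
Reagents that add atoms: none
Why: Steglich esterification brings in the side-chain stereocentre from the chiral pool; low temperature limits α-epimerisation of the activated acid, and with a silyl ether on O9 no acyl group can migrate.

Step 27
Reactants: 36 8-[(2S)-2-methylbutanoate]
Product: 37 9-alcohol
Conditions: PPTS, MeOH/CH2Cl2 (1:1), 0 °C
Reagents that add atoms: none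
Why: Mild acid methanolysis removes the secondary triethylsilyl ether far faster than the primary triisopropylsilyl ethers; acidic conditions do not move the branched ester from O8 to O9.

Step 28
Reactants: 37 9-alcohol
Product: 38 9-acetate (14,15-bis(triisopropylsilyl) ether of the target)
Conditions: Ac2O, pyridine, DMAP (cat.), CH2Cl2, 0 °C
Reagents that add atoms: acetic anhydride, CC(=O)OC(C)=O
Why: Acetylation with excess anhydride is faster than migration of the hindered branched acyl group, so the two esters end on the correct oxygens.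

Step 29
Reactants: 38 9-acetate
Product: 39 CNP0207247.12, (1(10)Z,4E,6R,7S,8R,9S)-9-acetoxy-14,15-dihydroxy-8-[(2S)-2-methylbutanoyloxy]germacra-1(10),4,11(13)-trien-12,6-olide
Conditions: HF·pyridine, pyridine, THF, 0 → 20 °C
Reagents that add atoms: none
Why: Buffered acidic fluoride cleaves both primary silyl ethers; the absence of basic fluoride avoids acetyl migration to O8 or O14 and conjugate addition to the methylene lactone.

## Compound list

1 | (2E)-penta-2,4-dienoic acid | C=C/C=C/C(=O)O | starting material
2 | (2E)-penta-2,4-dien-1-ol | C=C/C=C/CO | intermediate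
3 | triisopropyl{[(2E)-penta-2,4-dien-1-yl]oxy}silane | C=C/C=C/CO[Si](C(C)C)(C(C)C)C(C)C | intermediate
4 | ethyl (2E)-4-oxobut-2-enoate | CCOC(=O)/C=C/C=O | starting material
5 | ethyl (1S,2S,3S)-2-formyl-3-{[(triisopropylsilyl)oxy]methyl}cyclohex-4-ene-1-carboxylate | O=C[C@H]1[C@@H](CO[Si](C(C)C)(C(C)C)C(C)C)C=CC[C@@H]1C(=O)OCC | intermediate
6 | ethyl (1S,2S,3S)-2-formyl-3-{[(triisopropylsilyl)oxy]methyl}cyclohexane-1-carboxylate | O=C[C@H]1[C@@H](CO[Si](C(C)C)(C(C)C)C(C)C)CCC[C@@H]1C(=O)OCC | intermediate
7 | ethyl (1S,3S)-2-[(E)-(triethylsilyloxy)methylidene]-3-{[(triisopropylsilyl)oxy]methyl}cyclohexane-1-carboxylate | CCOC(=O)[C@H]1CCC[C@H](CO[Si](C(C)C)(C(C)C)C(C)C)/C1=C\O[Si](CC)(CC)CC | intermediate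
8 | (1S,3S)-2-[(E)-(triethylsilyloxy)methylidene]-3-{[(triisopropylsilyl)oxy]methyl}cyclohexane-1-carbaldehyde | O=C[C@H]1CCC[C@H](CO[Si](C(C)C)(C(C)C)C(C)C)/C1=C\O[Si](CC)(CC)CC | intermediate
9 | (E)-{(3S)-2-[(E)-(triethylsilyloxy)methylidene]-3-{[(triisopropylsilyl)oxy]methyl}cyclohexylidene}methyl acetate (ring-A diene) | CC(=O)O/C=C1\CCC[C@H](CO[Si](C(C)C)(C(C)C)C(C)C)/C1=C\O[Si](CC)(CC)CC | intermediate
10 | ethyl (2Z)-3-iodoprop-2-enoate | CCOC(=O)/C=C\I | starting material
11 | (4-methoxyphenyl)methanol | COc1ccc(CO)cc1 | starting material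
12 | ethyl (2Z)-3-[(4-methoxybenzyl)oxy]prop-2-enoate | CCOC(=O)/C=C\OCc1ccc(OC)cc1 | intermediate
13 | all-cis octalin ester: ethyl 9-acetoxy-8-(4-methoxybenzyloxy)-6-(triethylsilyloxy)-4-[(triisopropylsilyloxy)methyl]-Δ5(10)-octalin-7-carboxylate | CC(C)[Si](C(C)C)(C(C)C)OC[C@H]1CCCC2=C1[C@@H](O[Si](CC)(CC)CC)[C@@H](C(=O)OCC)[C@@H](OCc3ccc(OC)cc3)[C@H]2OC(C)=O | intermediate
14 | trans hydroxy ester: C7 epimer of 13 with free C9 hydroxyl | CC(C)[Si](C(C)C)(C(C)C)OC[C@H]1CCCC2=C1[C@@H](O[Si](CC)(CC)CC)[C@H](C(=O)OCC)[C@@H](OCc3ccc(OC)cc3)[C@H]2O | intermediate (not isolated)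
15 | octalin 7-carboxylic acid (carboxyl trans to O6 and O8; 9-hydroxy) | CC(C)[Si](C(C)C)(C(C)C)OC[C@H]1CCCC2=C1[C@@H](O[Si](CC)(CC)CC)[C@H](C(=O)O)[C@@H](OCc3ccc(OC)cc3)[C@H]2O | intermediate
16 | mixed isobutyl carbonic anhydride of 15 | CC(C)[Si](C(C)C)(C(C)C)OC[C@H]1CCCC2=C1[C@@H](O[Si](CC)(CC)CC)[C@H](C(=O)OC(=O)OCC(C)C)[C@@H](OCc3ccc(OC)cc3)[C@H]2O | intermediate (not isolated)
17 | C7 diazomethyl ketone | CC(C)[Si](C(C)C)(C(C)C)OC[C@H]1CCCC2=C1[C@@H](O[Si](CC)(CC)CC)[C@H](C(=O)C=[N+]=[N-])[C@@H](OCc3ccc(OC)cc3)[C@H]2O | intermediate
18 | octalin 7-acetic acid | CC(C)[Si](C(C)C)(C(C)C)OC[C@H]1CCCC2=C1[C@@H](O[Si](CC)(CC)CC)[C@H](CC(=O)O)[C@@H](OCc3ccc(OC)cc3)[C@H]2O | intermediate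
19 | triol acid (6,9,15-trihydroxy 7-acetic acid) | OC[C@H]1CCCC2=C1[C@@H](O)[C@H](CC(=O)O)[C@@H](OCc3ccc(OC)cc3)[C@H]2O | intermediate (not isolated)
20 | trans-fused 12,6-lactone diol (9,15-dihydroxy; 8-(4-methoxybenzyloxy)) | OC[C@H]1CCCC2=C1[C@H]3OC(=O)C[C@@H]3[C@@H](OCc4ccc(OC)cc4)[C@H]2O | intermediate
21 | lactone 15-oic acid (C4 carboxylic acid; 9-hydroxy) | OC(=O)[C@H]1CCCC2=C1[C@H]3OC(=O)C[C@@H]3[C@@H](OCc4ccc(OC)cc4)[C@H]2O | intermediate
22 | lactone 2,2,2-trichloroethyl ester (9-hydroxy) | ClC(Cl)(Cl)COC(=O)[C@H]1CCCC2=C1[C@H]3OC(=O)C[C@@H]3[C@@H](OCc4ccc(OC)cc4)[C@H]2O | intermediate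
23 | octalin lactone, key-step precursor (C4 trichloroethyl ester; C8 4-methoxybenzyl ether; C9 triethylsilyl ether; O6, O8, O9 cis, C11 and C15 on the other face) | ClC(Cl)(Cl)COC(=O)[C@H]1CCCC2=C1[C@H]3OC(=O)C[C@@H]3[C@@H](OCc4ccc(OC)cc4)[C@H]2O[Si](CC)(CC)CC | intermediate
24 | ten-membered 5,10-diketone with fused trans 12,6-lactone (C4 trichloroethyl ester; C8 4-methoxybenzyl ether; C9 triethylsilyl ether) | O=C1[C@@H](C(=O)OCC(Cl)(Cl)Cl)CCCC(=O)[C@H](O[Si](CC)(CC)CC)[C@H](OCc3ccc(OC)cc3)[C@H]2CC(=O)O[C@H]12 | intermediate
25 | bis(enol triflate) (C4=C5–OTf, C1=C10–OTf, ring-cis) | C1C(=O)O[C@@H]2/C(OS(=O)(=O)C(F)(F)F)=C(/C(=O)OCC(Cl)(Cl)Cl)CC/C=C(/OS(=O)(=O)C(F)(F)F)[C@H](O[Si](CC)(CC)CC)[C@H](OCc3ccc(OC)cc3)[C@@H]12 | intermediate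
26 | C10 enol triflate enoate (C5–H; C4 trichloroethyl ester) | C1C(=O)O[C@@H]2/C=C(/C(=O)OCC(Cl)(Cl)Cl)CC/C=C(/OS(=O)(=O)C(F)(F)F)[C@H](O[Si](CC)(CC)CC)[C@H](OCc3ccc(OC)cc3)[C@@H]12 | intermediate
27 | C10 enol triflate 15-oic acid | C1C(=O)O[C@@H]2/C=C(/C(=O)O)CC/C=C(/OS(=O)(=O)C(F)(F)F)[C@H](O[Si](CC)(CC)CC)[C@H](OCc3ccc(OC)cc3)[C@@H]12 | intermediate
28 | mixed isobutyl carbonic anhydride of 27 | C1C(=O)O[C@@H]2/C=C(/C(=O)OC(=O)OCC(C)C)CC/C=C(/OS(=O)(=O)C(F)(F)F)[C@H](O[Si](CC)(CC)CC)[C@H](OCc3ccc(OC)cc3)[C@@H]12 | intermediate (not isolated)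
29 | C10 enol triflate 15-ol | C1C(=O)O[C@@H]2/C=C(/CO)CC/C=C(/OS(=O)(=O)C(F)(F)F)[C@H](O[Si](CC)(CC)CC)[C@H](OCc3ccc(OC)cc3)[C@@H]12 | intermediate
30 | 14,15-diol (C9 triethylsilyl ether; C8 4-methoxybenzyl ether; saturated lactone) | C1C(=O)O[C@@H]2/C=C(/CO)CC/C=C(/CO)[C@H](O[Si](CC)(CC)CC)[C@H](OCc3ccc(OC)cc3)[C@@H]12 | intermediate
31 | 14,15-bis(triisopropylsilyl) ether | C1C(=O)O[C@@H]2/C=C(/CO[Si](C(C)C)(C(C)C)C(C)C)CC/C=C(/CO[Si](C(C)C)(C(C)C)C(C)C)[C@H](O[Si](CC)(CC)CC)[C@H](OCc3ccc(OC)cc3)[C@@H]12 | intermediate
32 | Mannich base (11-(dimethylaminomethyl) lactone; C11 epimers) | CN(C)CC1C(=O)O[C@@H]2/C=C(/CO[Si](C(C)C)(C(C)C)C(C)C)CC/C=C(/CO[Si](C(C)C)(C(C)C)C(C)C)[C@H](O[Si](CC)(CC)CC)[C@H](OCc3ccc(OC)cc3)[C@@H]12 | intermediate (not isolated)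
33 | α-methylene lactone (C8 4-methoxybenzyl ether; C9 triethylsilyl ether) | C=C1C(=O)O[C@@H]2/C=C(/CO[Si](C(C)C)(C(C)C)C(C)C)CC/C=C(/CO[Si](C(C)C)(C(C)C)C(C)C)[C@H](O[Si](CC)(CC)CC)[C@H](OCc3ccc(OC)cc3)[C@@H]12 | intermediate
34 | 8-alcohol | C=C1C(=O)O[C@@H]2/C=C(/CO[Si](C(C)C)(C(C)C)C(C)C)CC/C=C(/CO[Si](C(C)C)(C(C)C)C(C)C)[C@H](O[Si](CC)(CC)CC)[C@H](O)[C@@H]12 | intermediate
35 | (2S)-2-methylbutanoic acid | CC[C@H](C)C(=O)O | starting material
36 | 8-[(2S)-2-methylbutanoate] (C9 triethylsilyl ether) | C=C1C(=O)O[C@@H]2/C=C(/CO[Si](C(C)C)(C(C)C)C(C)C)CC/C=C(/CO[Si](C(C)C)(C(C)C)C(C)C)[C@H](O[Si](CC)(CC)CC)[C@H](OC(=O)[C@@H](C)CC)[C@@H]12 | intermediate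
37 | 9-alcohol | C=C1C(=O)O[C@@H]2/C=C(/CO[Si](C(C)C)(C(C)C)C(C)C)CC/C=C(/CO[Si](C(C)C)(C(C)C)C(C)C)[C@H](O)[C@H](OC(=O)[C@@H](C)CC)[C@@H]12 | intermediate
38 | 9-acetate, 14,15-bis(triisopropylsilyl) ether of the target | C=C1C(=O)O[C@@H]2/C=C(/CO[Si](C(C)C)(C(C)C)C(C)C)CC/C=C(/CO[Si](C(C)C)(C(C)C)C(C)C)[C@H](OC(C)=O)[C@H](OC(=O)[C@@H](C)CC)[C@@H]12 | intermediate
39 | CNP0207247.12, (1(10)Z,4E,6R,7S,8R,9S)-9-acetoxy-14,15-dihydroxy-8-[(2S)-2-methylbutanoyloxy]germacra-1(10),4,11(13)-trien-12,6-olide | C=C1C(=O)O[C@@H]2/C=C(/CO)CC/C=C(/CO)[C@H](OC(C)=O)[C@H](OC(=O)[C@@H](C)CC)[C@@H]12 | target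

## Step count and least certain steps

Total step count: 29. Longest linear sequence: 28 steps (steps 1–7 and 9–29, from acid 1); step 8 is the only side branch.

**Step 17 (key step).** Once the olefin is consumed, ozone may begin to attack the electron-rich anisyl ring of the C8 ether. A carbonyl oxide that escapes methanol may also rearrange with migration of the oxygen-bearing C6 or C9, inserting oxygen into the ring. Both would lower the yield of the diketone without being easy to detect at the end-point. The fallback avoids ozone: octalin 23 is epoxidised with mCPBA (NaHCO3, CH2Cl2, 0 °C) to the 5,10-epoxide F1, and either face serves. F1 is then cleaved with H5IO6 in THF/H2O, which opens the epoxide and cuts the resulting diol in one operation, and the route is rejoined at diketone 24.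

**Step 9.** The dienophile is deactivated by its own alkoxy donor, so the temperature needed may degrade the bis(enol) diene before cycloaddition. Endo selectivity (which sets C8) and regioselectivity rest on moderate preferences, not on a constraint. The fallback makes the reaction intramolecular. Aldehyde 8 is converted with iPr2SiCl2, Et3N and the sodium enolate of ethyl 3-oxopropanoate into the mixed bis(enol) silyl ketal F2, in which the E-acrylate is tied to O9. Heating F2 in toluene gives the tethered cycloadduct F3. The five-membered tether forces C8–C9 bonding with O8 cis to O9, and the E-olefin places the ester trans, so no epimerisation is needed. Mild methanolysis (K2CO3, MeOH, 0 °C) of the strained silylene gives the 8,9-diol F4. Stannylene-directed alkylation (Bu2SnO, then 4-methoxybenzyl chloride, CsF) at the equatorial O8 returns the route at hydroxy ester 14.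

**Step 18.** With two equivalents of a strong base, deprotonation or elimination within the trichloroethyl ester, or partial enolisation of the lactone, may compete. The next step then depends on distinguishing two triflates. The fallback takes the ketones one at a time. Diketone 24 is treated with Tf2O and iPr2NEt (CH2Cl2, −78 °C), which triflates only the β-keto ester and gives the keto triflate F5. Palladium-catalysed formate reduction (Pd(OAc)2, PPh3, HCO2H, Et3N) gives the keto enoate F6 with the C10 ketone untouched. Kinetic enolisation of this single ketone with KN(SiMe3)2 and the same triflimide then gives triflate 26, where the route continues.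

**Step 3.** An acyclic, mono-substituted diene may add too slowly to the iminium ion of a β-substituted enal, so hydrolytic side reactions or poor endo/exo control may take over and erode the enantiomeric purity of C4. The fallback replaces catalyst control by an auxiliary. Diene 3 is combined with the fumarate-derived imide F7, prepared from the acid chloride of monoethyl fumarate and lithiated (4S)-4-benzyl-1,3-oxazolidin-2-one. Under Et2AlCl at −78 °C the chelated imide gives the endo adduct F8 with the same regiochemistry and facial sense. LiBH4 reduces the imide selectively to the alcohol ester F9, and oxidation with the Dess–Martin periodinane returns the route at aldehyde 5.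

## Further compounds

F1 | step 17 | 5,10-epoxide of octalin lactone 23 | ClC(Cl)(Cl)COC(=O)[C@H]1CCC[C@]23O[C@]12[C@H]4OC(=O)C[C@@H]4[C@@H](OCc5ccc(OC)cc5)[C@H]3O[Si](CC)(CC)CC
F2 | step 9 | mixed bis(enol) diisopropylsilyl ketal of aldehyde 8 and ethyl (E)-3-hydroxyacrylate | CCOC(=O)/C=C/O[Si](C(C)C)(C(C)C)O/C=C1\CCC[C@H](CO[Si](C(C)C)(C(C)C)C(C)C)/C1=C\O[Si](CC)(CC)CC
F3 | step 9 | tethered cycloadduct: 8,9-O-diisopropylsilylene octalin 7-carboxylate (ester trans to O6 and O8) | CC(C)[Si](C(C)C)(C(C)C)OC[C@H]1CCCC2=C1[C@@H](O[Si](CC)(CC)CC)[C@H](C(=O)OCC)[C@H]3O[Si](C(C)C)(C(C)C)O[C@@H]23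
F4 | step 9 | cis-8,9-diol octalin 7-carboxylate | CC(C)[Si](C(C)C)(C(C)C)OC[C@H]1CCCC2=C1[C@@H](O[Si](CC)(CC)CC)[C@H](C(=O)OCC)[C@@H](O)[C@H]2O
F5 | step 18 | C5 enol triflate of the β-keto ester with free C10 ketone | C1C(=O)O[C@@H]2/C(OS(=O)(=O)C(F)(F)F)=C(/C(=O)OCC(Cl)(Cl)Cl)CCCC(=O)[C@H](O[Si](CC)(CC)CC)[C@H](OCc3ccc(OC)cc3)[C@@H]12
F6 | step 18 | C4=C5 enoate with free C10 ketone | C1C(=O)O[C@@H]2/C=C(/C(=O)OCC(Cl)(Cl)Cl)CCCC(=O)[C@H](O[Si](CC)(CC)CC)[C@H](OCc3ccc(OC)cc3)[C@@H]12
F7 | step 3 | ethyl (2E)-4-[(4S)-4-benzyl-2-oxo-1,3-oxazolidin-3-yl]-4-oxobut-2-enoate | CCOC(=O)/C=C/C(=O)N1[C@@H](Cc2ccccc2)COC1=O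
F8 | step 3 | imide cycloadduct (acyl oxazolidinone in place of the formyl group of 5) | O=C([C@H]1[C@@H](CO[Si](C(C)C)(C(C)C)C(C)C)C=CC[C@@H]1C(=O)OCC)N2[C@@H](Cc3ccccc3)COC2=O
F9 | step 3 | ethyl (1S,2S,3S)-2-(hydroxymethyl)-3-{[(triisopropylsilyl)oxy]methyl}cyclohex-4-ene-1-carboxylate | OC[C@H]1[C@@H](CO[Si](C(C)C)(C(C)C)C(C)C)C=CC[C@@H]1C(=O)OCC
A1 | alternative 1 | 14,15-bis(tert-butyldimethylsilyl) ether of the target | C=C1C(=O)O[C@@H]2/C=C(/CO[Si](C)(C)C(C)(C)C)CC/C=C(/CO[Si](C)(C)C(C)(C)C)[C@H](OC(C)=O)[C@H](OC(=O)[C@@H](C)CC)[C@@H]12
A2 | alternative 1 | C6 carbinol with C7 ethynyl group, fully acylated ten-membered ring | O[C@@H]1/C=C(/CO[Si](C)(C)C(C)(C)C)CC/C=C(/CO[Si](C)(C)C(C)(C)C)[C@H](OC(C)=O)[C@H](OC(=O)[C@@H](C)CC)[C@H]1C#C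
A3 | alternative 2 | ring-cis,ring-cis cyclodecadienone with C9 ketone | O=C1/C(CO[Si](C(C)C)(C(C)C)C(C)C)=C\CC/C(CO[Si](C(C)C)(C(C)C)C(C)C)=C\[C@@H](O[Si](C)(C)C(C)(C)C)[C@H](C(=C)CO[Si](C)(C)C(C)(C)C)[C@H]1OCc2ccc(OC)cc2
A4 | alternative 3 | ten-membered C6 carbinol with 2-substituted allyl arm on C7 | O[C@@H]1/C=C(/CO[Si](C(C)C)(C(C)C)C(C)C)CC/C=C(/CO[Si](C(C)C)(C(C)C)C(C)C)[C@H](O[Si](CC)(CC)CC)[C@H](OCc2ccc(OC)cc2)[C@H]1C(=C)CO[Si](C)(C)C(C)(C)C
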